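The six carbons of ring A, its ester carbonyl carbon and the seven-carbon 2-oxoheptyl branch make up one unbranched fourteen-carbon chain that carries oxygen on C1, C3, C5, C7 and C9. The route therefore cuts the C1–C6 bond of ring A. The precursor is a linear 3,5,7-trioxooctanoate already esterified to the ring B phenol, with the side-chain ketone (chain C9) held as a dioxolane. In one operation an intramolecular aldol between the C2 methylene and the C7 ketone, followed by loss of water, creates ring A as a resorcylate with the hindered depside ester in place. That ester is made earlier, when the ring B phenol adds to an unhindered acylketene released from a diketo-dioxinone.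

Key step: step 10

Remark (assumption): the target has no stereocentre and no configurationally stable axis, so it is a single achiral compound and no step has to control configuration.
Remark (numbering and design): chain numbers start at the aryl ester carbonyl (C1) and end at the ketal carbon (C9); ring A numbers start at the carbon bearing the ester. Precursor 14 keeps a benzyl ester on ring B and a 1,3-dioxolane at C9, since both survive heat, amine base and buffered acid and both leave in the closing operation. The temporary group on the ring B 4-OH is therefore allyl, which is orthogonal to benzyl.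

Step 1
Reactants: 1 ethyl 3-oxooctanoate
Product: 2 ethyl 2-(2-pentyl-1,3-dioxolan-2-yl)acetate
Conditions: HOCH2CH2OH, p-TsOH·H2O (cat.), toluene, reflux, Dean–Stark
Reagents that add atoms: ethylene glycol, OCCO
Why: Acid-catalysed ketalisation of the ketone of a β-keto ester with azeotropic removal of water is routine and leaves the ester untouched.

Step 2
Reactants: 2 ethyl 2-(2-pentyl-1,3-dioxolan-2-yl)acetate
Product: 3 N-methoxy-N-methyl-2-(2-pentyl-1,3-dioxolan-2-yl)acetamide
Conditions: MeNH(OMe)·HCl, i-PrMgCl, THF, −20 → 0 °C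
Reagents that add atoms: N,O-dimethylhydroxylamine hydrochloride, CNOC.Cl
Why: The chloromagnesium amide formed in situ aminolyses the ethyl ester directly (ester to Weinreb amide exchange) at a temperature at which the ketal and the α-methylene should be left alone.

Step 3
Reactants: 4 2,2,6-trimethyl-4H-1,3-dioxin-4-one
Product: 5 2,2-dimethyl-6-(2-oxopropyl)-4H-1,3-dioxin-4-one
Conditions: LiHMDS, THF, −78 °C; then AcCl, −78 °C (4 and base each 2 equiv per AcCl)
Reagents that add atoms: acetyl chloride, CC(Cl)=O
Why: γ-Deprotonation gives the vinylogous lithium enolate, which is C-acylated at the exocyclic carbon by acetyl chloride (vinylogous Claisen-type acylation), the second equivalent of enolate taking up the proton of the more acidic product.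

Step 4
Reactants: 5 2,2-dimethyl-6-(2-oxopropyl)-4H-1,3-dioxin-4-one; 3 N-methoxy-N-methyl-2-(2-pentyl-1,3-dioxolan-2-yl)acetamide
Product: 6 2,2-dimethyl-6-[2,4-dioxo-5-(2-pentyl-1,3-dioxolan-2-yl)pentyl]-4H-1,3-dioxin-4-one
Conditions: LDA (2.1 equiv per 5), THF, −78 °C; then 3 (0.5 equiv), −78 → −40 °C; pH 5 buffer quench
Reagents that add atoms: none
Why: The dianion of the β-keto-dioxinone reacts at its terminal, more basic carbanion, and the Weinreb amide stops at the chelated tetrahedral adduct, so a single Claisen-type C-acylation of the dianion is expected, with the excess dianion covering proton transfer to the product.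

Step 5
Reactants: 7 olivetol (5-pentylbenzene-1,3-diol)
Product: 8 olivetolic acid (2,4-dihydroxy-6-pentylbenzoic acid)
Conditions: MeOMgOCO2Me (2 M in DMF), 120 °C; then cold aq HCl
Reagents that add atoms: methyl magnesium carbonate, COC(=O)O[Mg]OC
Why: Methyl magnesium carbonate carboxylates a phenol ortho to its hydroxyl through a magnesium chelate (Kolbe–Schmitt-type carboxylation), a known conversion of olivetol into olivetolic acid, and cold acidification avoids decarboxylation.

Step 6
Reactants: 8 olivetolic acid
Product: 9 benzyl 2,4-dihydroxy-6-pentylbenzoate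
Conditions: BnBr, KHCO3, DMF, rt
Reagents that add atoms: benzyl bromide, BrCc1ccccc1
Why: Hydrogencarbonate ionises only the carboxylic acid, so SN2 alkylation of the carboxylate with benzyl bromide should give the ester and leave both phenols free.

Step 7
Reactants: 9 benzyl 2,4-dihydroxy-6-pentylbenzoate
Product: 11 benzyl 2-methoxy-6-pentyl-4-(prop-2-en-1-yloxy)benzoate, via 4-O-allyl ether 10 (not isolated)
Conditions: allyl bromide (1.05 equiv), K2CO3, DMF, rt; then MeI (excess), 40 °C
Reagents that add atoms: allyl bromide, C=CCBr; iodomethane, CI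
Why: In this sequential Williamson etherification the free 4-OH is alkylated first because the 2-OH is hydrogen-bonded to the ester carbonyl and reacts only with excess iodomethane on warming, so the allyl group should go to O-4 and the methyl group to O-2.

Step 8
Reactants: 11 benzyl 2-methoxy-6-pentyl-4-(prop-2-en-1-yloxy)benzoate
Product: 12 benzyl 4-hydroxy-2-methoxy-6-pentylbenzoate
Conditions: Pd(PPh3)4 (cat.), morpholine, THF, rt
Reagents that add atoms: none
Why: Pd(0) ionises the aryl allyl ether to a π-allyl complex that morpholine captures (Tsuji–Trost deallylation), conditions to which the benzyl ester and the methyl ether are inert.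

Step 9
Reactants: 6 2,2-dimethyl-6-[2,4-dioxo-5-(2-pentyl-1,3-dioxolan-2-yl)pentyl]-4H-1,3-dioxin-4-one; 12 benzyl 4-hydroxy-2-methoxy-6-pentylbenzoate
Product: 14 benzyl 2-methoxy-6-pentyl-4-{[3,5,7-trioxo-8-(2-pentyl-1,3-dioxolan-2-yl)octanoyl]oxy}benzoate, via acylketene 13 (not isolated)
Conditions: toluene, 110 °C (12 in slight excess); evaporate, crude 14 used directly
Reagents that add atoms: none
Why: Retro-hetero-Diels–Alder fragmentation of the dioxinone expels acetone and releases an acylketene whose sp carbon is unhindered, and the unhindered 4-OH of 12 adds to it (acylketene trapping by a phenol) to give the aryl β-keto ester without a coupling agent.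

Step 10
Reactants: 14 benzyl 2-methoxy-6-pentyl-4-{[3,5,7-trioxo-8-(2-pentyl-1,3-dioxolan-2-yl)octanoyl]oxy}benzoate
Product: 16 benzyl 4-({2,4-dihydroxy-6-[(2-pentyl-1,3-dioxolan-2-yl)methyl]benzoyl}oxy)-2-methoxy-6-pentylbenzoate, via aldol adduct 15 (not isolated)
Conditions: Et3N, CH2Cl2, 0 °C → rt; then AcOH, 4 Å MS, rt
Reagents that add atoms: none
Why: Triethylamine forms the enolate at C2, the most acidic methylene because it lies between the aryl ester and the C3 ketone, and this carbon adds to the C7 carbonyl to make the C2–C7 bond (C1–C6 of ring A); the tertiary aldol 15 then loses water and C3 and C5 enolise to give the aromatic 2,4-dihydroxybenzoate. The closest known reaction type is the base-mediated aldol cycloaromatisation of alkyl 3,5,7-trioxoalkanoates obtained from dioxinone-derived acylketenes, applied here to an aryl ester. Ring A closes in a 6-(enolendo)-exo-trig mode when the nucleophile is written as the C2=C3 ketone enolate, a mode allowed for six-membered rings. No stereocentre has to be controlled, because the two centres of 15 are erased on aromatisation. The step needs C2-to-C7 aldol to be faster than attack of the C5 enol oxygen or of C6 on the ester carbonyl (pyranone or phloroglucinol closure with loss of the ring B phenoxide) and faster than E1cB return to the ketene; the substrate secures this through the doubly activated C2–H, through the dioxolane at C9, which leaves C8 non-acidic and C7 as the only ketone that C2 can reach in a six-membered aldol, and through the irreversible aromatisation that drains the aldol equilibrium. A weak amine base in a non-nucleophilic solvent, followed by buffered acid over molecular sieves, should avoid transesterification of the aryl ester and hydrolysis of the ketal.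

Step 11
Reactants: 16 benzyl 4-({2,4-dihydroxy-6-[(2-pentyl-1,3-dioxolan-2-yl)methyl]benzoyl}oxy)-2-methoxy-6-pentylbenzoate
Product: 17 benzyl 4-({2-hydroxy-4-methoxy-6-[(2-pentyl-1,3-dioxolan-2-yl)methyl]benzoyl}oxy)-2-methoxy-6-pentylbenzoate
Conditions: MeI (1.1 equiv), K2CO3 (1.1 equiv), acetone, rt
Reagents that add atoms: iodomethane, CI
Why: The ring A 4-OH, para to the ester carbonyl and not hydrogen-bonded, is the more acidic phenol, so Williamson methylation with one equivalent of iodomethane should occur there while the chelated 2-OH and the hindered depside ester remain.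

Step 12
Reactants: 17 benzyl 4-({2-hydroxy-4-methoxy-6-[(2-pentyl-1,3-dioxolan-2-yl)methyl]benzoyl}oxy)-2-methoxy-6-pentylbenzoate
Product: 19 confluentic acid, via ketal acid 18 (not isolated)
Conditions: H2 (1 atm), Pd/C, EtOAc, rt; filter; then 1 M aq HCl, THF, rt
Reagents that add atoms: water, O
Why: Hydrogenolysis cleaves only the benzylic C–O bond of the ester, and dilute aqueous acid then hydrolyses the dialkyl ketone dioxolane (acetal hydrolysis) at room temperature, where the aryl ester, the methyl ethers and the released ketone should be stable.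

Compound list
1 | ethyl 3-oxooctanoate | CCCCCC(=O)CC(=O)OCC | starting material
2 | ethyl 2-(2-pentyl-1,3-dioxolan-2-yl)acetate | CCCCCC1(CC(=O)OCC)OCCO1 | intermediate
3 | N-methoxy-N-methyl-2-(2-pentyl-1,3-dioxolan-2-yl)acetamide | CCCCCC1(CC(=O)N(C)OC)OCCO1 | intermediate
4 | 2,2,6-trimethyl-4H-1,3-dioxin-4-one | CC1=CC(=O)OC(C)(C)O1 | starting material
5 | 2,2-dimethyl-6-(2-oxopropyl)-4H-1,3-dioxin-4-one | CC(=O)CC1=CC(=O)OC(C)(C)O1 | intermediate
6 | 2,2-dimethyl-6-[2,4-dioxo-5-(2-pentyl-1,3-dioxolan-2-yl)pentyl]-4H-1,3-dioxin-4-one | CCCCCC1(CC(=O)CC(=O)CC2=CC(=O)OC(C)(C)O2)OCCO1 | intermediate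
7 | olivetol (5-pentylbenzene-1,3-diol) | CCCCCc1cc(O)cc(O)c1 | starting material
8 | olivetolic acid (2,4-dihydroxy-6-pentylbenzoic acid) | CCCCCc1cc(O)cc(O)c1C(=O)O | intermediate
9 | benzyl 2,4-dihydroxy-6-pentylbenzoate | CCCCCc1cc(O)cc(O)c1C(=O)OCc1ccccc1 | intermediate
10 | benzyl 2-hydroxy-6-pentyl-4-(prop-2-en-1-yloxy)benzoate | CCCCCc1cc(OCC=C)cc(O)c1C(=O)OCc1ccccc1 | intermediate
11 | benzyl 2-methoxy-6-pentyl-4-(prop-2-en-1-yloxy)benzoate | CCCCCc1cc(OCC=C)cc(OC)c1C(=O)OCc1ccccc1 | intermediate
12 | benzyl 4-hydroxy-2-methoxy-6-pentylbenzoate | CCCCCc1cc(O)cc(OC)c1C(=O)OCc1ccccc1 | intermediate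
13 | 8-(2-pentyl-1,3-dioxolan-2-yl)oct-1-ene-1,3,5,7-tetrone (acylketene) | CCCCCC1(CC(=O)CC(=O)CC(=O)C=C=O)OCCO1 | intermediate
14 | benzyl 2-methoxy-6-pentyl-4-{[3,5,7-trioxo-8-(2-pentyl-1,3-dioxolan-2-yl)octanoyl]oxy}benzoate (keto form drawn) | CCCCCC1(CC(=O)CC(=O)CC(=O)CC(=O)Oc2cc(CCCCC)c(C(=O)OCc3ccccc3)c(OC)c2)OCCO1 | intermediate
15 | benzyl 4-[({2-hydroxy-4,6-dioxo-2-[(2-pentyl-1,3-dioxolan-2-yl)methyl]cyclohexyl}carbonyl)oxy]-2-methoxy-6-pentylbenzoate (mixture of racemic diastereomers) | CCCCCC1(CC2(O)CC(=O)CC(=O)C2C(=O)Oc2cc(CCCCC)c(C(=O)OCc3ccccc3)c(OC)c2)OCCO1 | intermediate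
16 | benzyl 4-({2,4-dihydroxy-6-[(2-pentyl-1,3-dioxolan-2-yl)methyl]benzoyl}oxy)-2-methoxy-6-pentylbenzoate | CCCCCC1(Cc2cc(O)cc(O)c2C(=O)Oc2cc(CCCCC)c(C(=O)OCc3ccccc3)c(OC)c2)OCCO1 | intermediate
17 | benzyl 4-({2-hydroxy-4-methoxy-6-[(2-pentyl-1,3-dioxolan-2-yl)methyl]benzoyl}oxy)-2-methoxy-6-pentylbenzoate | CCCCCC1(Cc2cc(OC)cc(O)c2C(=O)Oc2cc(CCCCC)c(C(=O)OCc3ccccc3)c(OC)c2)OCCO1 | intermediate
18 | 4-({2-hydroxy-4-methoxy-6-[(2-pentyl-1,3-dioxolan-2-yl)methyl]benzoyl}oxy)-2-methoxy-6-pentylbenzoic acid | CCCCCC1(Cc2cc(OC)cc(O)c2C(=O)Oc2cc(CCCCC)c(C(=O)O)c(OC)c2)OCCO1 | intermediate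
19 | confluentic acid (4-{[2-hydroxy-4-methoxy-6-(2-oxoheptyl)benzoyl]oxy}-2-methoxy-6-pentylbenzoic acid) | CCCCCC(=O)Cc1cc(OC)cc(O)c1C(=O)Oc1cc(CCCCC)c(C(=O)O)c(OC)c1 | target

Total step count: 12.
Longest linear sequence: 8 steps (olivetol 7 through steps 5, 6, 7, 8, 9, 10, 11 and 12 to 19).

Steps most likely to fail

1. Step 10. The ring B phenoxide may be expelled, by lactonisation of the C5 enol oxygen onto C1 or by E1cB elimination to the ketene, faster than the C2-to-C7 aldol closes ring A. The fallback makes ring A on an ester with a poor leaving group and forms the depside bond afterwards. It sets out from 6, which is heated in toluene with benzyl alcohol to give benzyl 3,5,7-trioxo-8-(2-pentyl-1,3-dioxolan-2-yl)octanoate F1. Et3N and then buffered acid should cyclise and aromatise this to benzyl 2,4-dihydroxy-6-[(2-pentyl-1,3-dioxolan-2-yl)methyl]benzoate F2. Selective methylation of its 4-OH (MeI, K2CO3, acetone) gives benzyl 2-hydroxy-4-methoxy-6-[(2-pentyl-1,3-dioxolan-2-yl)methyl]benzoate F3, and hydrogenolysis (H2, Pd/C) gives 2-hydroxy-4-methoxy-6-[(2-pentyl-1,3-dioxolan-2-yl)methyl]benzoic acid F4. Carbodiimide esterification of F4 with phenol 12 (DCC, toluene, rt, the classical depside coupling of an ortho-hydroxybenzoic acid) returns to the route at 17.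

2. Step 9. The enolised chain of the acylketene may capture the ketene intramolecularly (pyranone closure) before the weakly nucleophilic phenol adds. The fallback closes the arene before any ketene is made. It sets out from 6, which is not thermolysed: Et3N in CH2Cl2 should let the dioxinone C5 add to the distal side-chain ketone and, after dehydration, give 7-hydroxy-2,2-dimethyl-5-[(2-pentyl-1,3-dioxolan-2-yl)methyl]-4H-1,3-benzodioxin-4-one F5. Methylation (MeI, K2CO3, acetone) gives 7-methoxy-2,2-dimethyl-5-[(2-pentyl-1,3-dioxolan-2-yl)methyl]-4H-1,3-benzodioxin-4-one F6. Irradiation of F6 near 300 nm in CH2Cl2 with 12 should release the quinone ketene 3-methoxy-6-(oxomethylidene)-5-[(2-pentyl-1,3-dioxolan-2-yl)methyl]cyclohexa-2,4-dien-1-one F7, which has no competing internal carbon or enol nucleophile and is trapped by the phenol. This returns to the route at 17.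

3. Step 4. The basic dianion may deprotonate the α-methylene of the Weinreb amide, with β-elimination that opens the dioxolane, or proton transfer may stop the acylation. The fallback replaces the acylation by an aldol addition and an oxidation. It sets out from 2, which DIBAL-H at −78 °C reduces to 2-(2-pentyl-1,3-dioxolan-2-yl)acetaldehyde F8. The dianion of 5 should add to this aldehyde far faster than it enolises it, giving racemic 6-[4-hydroxy-2-oxo-5-(2-pentyl-1,3-dioxolan-2-yl)pentyl]-2,2-dimethyl-4H-1,3-dioxin-4-one F9. Dess–Martin oxidation of the β-hydroxy ketone returns to the route at 6.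

Further compounds
F1 | step 10 | benzyl 3,5,7-trioxo-8-(2-pentyl-1,3-dioxolan-2-yl)octanoate | CCCCCC1(CC(=O)CC(=O)CC(=O)CC(=O)OCc2ccccc2)OCCO1
F2 | step 10 | benzyl 2,4-dihydroxy-6-[(2-pentyl-1,3-dioxolan-2-yl)methyl]benzoate | CCCCCC1(Cc2cc(O)cc(O)c2C(=O)OCc2ccccc2)OCCO1
F3 | step 10 | benzyl 2-hydroxy-4-methoxy-6-[(2-pentyl-1,3-dioxolan-2-yl)methyl]benzoate | CCCCCC1(Cc2cc(OC)cc(O)c2C(=O)OCc2ccccc2)OCCO1
F4 | step 10 | 2-hydroxy-4-methoxy-6-[(2-pentyl-1,3-dioxolan-2-yl)methyl]benzoic acid | CCCCCC1(Cc2cc(OC)cc(O)c2C(=O)O)OCCO1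
F5 | step 9 | 7-hydroxy-2,2-dimethyl-5-[(2-pentyl-1,3-dioxolan-2-yl)methyl]-4H-1,3-benzodioxin-4-one | CCCCCC1(Cc2cc(O)cc3OC(C)(C)OC(=O)c23)OCCO1
F6 | step 9 | 7-methoxy-2,2-dimethyl-5-[(2-pentyl-1,3-dioxolan-2-yl)methyl]-4H-1,3-benzodioxin-4-one | CCCCCC1(Cc2cc(OC)cc3OC(C)(C)OC(=O)c23)OCCO1
F7 | step 9 | 3-methoxy-6-(oxomethylidene)-5-[(2-pentyl-1,3-dioxolan-2-yl)methyl]cyclohexa-2,4-dien-1-one | O=C=C1C(=O)C=C(OC)C=C1CC1(CCCCC)OCCO1
F8 | step 4 | 2-(2-pentyl-1,3-dioxolan-2-yl)acetaldehyde | CCCCCC1(CC=O)OCCO1
F9 | step 4 | 6-[4-hydroxy-2-oxo-5-(2-pentyl-1,3-dioxolan-2-yl)pentyl]-2,2-dimethyl-4H-1,3-dioxin-4-one (racemic) | CCCCCC1(CC(O)CC(=O)CC2=CC(=O)OC(C)(C)O2)OCCO1
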